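**Strategy.** The cyclohexane is disconnected across its C1–C2 and C3–C4 bonds (C1 = ylidene carbon, C3 = quaternary carbon). An intramolecular Diels–Alder reaction of a vinylallene, tethered through an ester to (2E)-geranylgeranic acid, closes the carbocycle and a temporary δ-lactone at once. It exploits the contiguous C2/C3/C4 stereotriad and the exocyclic tetrasubstituted C1=C bond: dienophile geometry sets C2/C3, the E-propenyl terminus sets C4, the allene axis sets the absolute sense, and the lactone locks the alkene geometry. The precursor is the acyclic (aS)-2-methylhepta-2,3,5-trienyl geranylgeranoate; lactone opening with two-carbon extension, diimide reduction and allylic oxidation finish the synthesis.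

Key step: step 7

Ring locants used below: C1 ylidene carbon, C2 CH bearing the hydroxypropyl chain, C3 quaternary carbon, C4 CH(CH3), C5 and C6 the CH2 groups.

Assumption: the (R,R)-ProPhenol/Me2Zn catalyst is taken to deliver the alkynyl group to the Re face of crotonaldehyde (4S carbinol); if the sense of induction is the opposite, the (S,S)-ligand is used instead.

**Step 1**
Reactants: 1 (2E,6E,10E)-geranylgeraniol
Product: 2 (2E,6E,10E)-geranylgeranial
Conditions: activated MnO2, CH2Cl2, rt
Reagents that add atoms: none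
Why: MnO2 should oxidise only the allylic alcohol (allylic oxidation), leaving the isolated trisubstituted alkenes and the 2E geometry untouched.

**Step 2**
Reactants: 2 (2E,6E,10E)-geranylgeranial
Product: 3 (2E,6E,10E)-geranylgeranic acid
Conditions: NaClO2, NaH2PO4, 2-methyl-2-butene, t-BuOH/H2O, 0 °C to rt
Reagents that add atoms: sodium chlorite, [Na+].[O-]Cl=O
Why: Pinnick oxidation with 2-methyl-2-butene as hypochlorite scavenger should give the acid without E/Z isomerisation or chlorination of the polyene.

**Step 3**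
Reactants: 4 (E)-crotonaldehyde; 5 tert-butyldimethyl(prop-2-yn-1-yloxy)silane
Product: 6 (4S,5E)-1-[(tert-butyldimethylsilyl)oxy]hept-5-en-2-yn-4-ol
Conditions: (R,R)-ProPhenol (10 mol%), Me2Zn, Ph3P=O (20 mol%), PhMe, 0 °C
Reagents that add atoms: none
Why: Zn–ProPhenol-catalysed enantioselective 1,2-alkynylation of an enal; the dinuclear zinc catalyst differentiates the aldehyde faces and sets the 4S carbinol.

**Step 4**
Reactants: 6 (4S,5E)-1-[(tert-butyldimethylsilyl)oxy]hept-5-en-2-yn-4-ol
Product: 8 tert-butyldimethyl{[(aS,5E)-2-methylhepta-2,3,5-trien-1-yl]oxy}silane, via propargylic mesylate 7 (not isolated)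
Conditions: n-BuLi, MsCl, THF, −78 °C; then MeMgBr, CuBr·SMe2, LiBr, −78 to −40 °C
Reagents that add atoms: methylmagnesium bromide, C[Mg]Br
Why: In situ mesylation followed by anti-selective SN2′ displacement with a methylcopper reagent (organocuprate propargylic substitution) should transfer the carbinol configuration to the allene axis (4S → aS), the alkyne being attacked in preference to the propenyl group as in vinylallene syntheses from alkenyl-substituted propargylic esters.

**Step 5**
Reactants: 8 tert-butyldimethyl{[(aS,5E)-2-methylhepta-2,3,5-trien-1-yl]oxy}silane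
Product: 9 (aS,5E)-2-methylhepta-2,3,5-trien-1-ol
Conditions: TBAF, THF, 0 °C
Reagents that add atoms: none
Why: Fluoride-mediated silyl ether cleavage; the vinylallene is inert to TBAF and its axis is not affected.

**Step 6**
Reactants: 3 (2E,6E,10E)-geranylgeranic acid; 9 (aS,5E)-2-methylhepta-2,3,5-trien-1-ol
Product: 10 (aS,5E)-2-methylhepta-2,3,5-trien-1-yl (2E,6E,10E)-geranylgeranoate
Conditions: DCC, DMAP (cat.), CH2Cl2, 0 °C to rt
Reagents that add atoms: none
Why: Steglich esterification joins the fragments under mild activation; the low temperature should limit deconjugation of the β,β-disubstituted enoate and the allene is untouched.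

**Step 7**
Reactants: 10 (aS,5E)-2-methylhepta-2,3,5-trien-1-yl (2E,6E,10E)-geranylgeranoate
Product: 11 (7R,8R,8aS)-4,7,8-trimethyl-8-[(3E,7E)-4,8,12-trimethyltrideca-3,7,11-trien-1-yl]-3,7,8,8a-tetrahydro-1H-isochromen-1-one
Conditions: PhMe (0.01 M), BHT (cat.), 130 °C, sealed tube
Reagents that add atoms: none
Why: Thermal, concerted but asynchronous [4+2] cycloaddition in which the s-cis vinylallene (central allene carbon and propenyl CH as diene termini) adds across the ester-activated 2E double bond of the geranylgeranoate; the closest known reaction type is the intramolecular Diels–Alder reaction of vinylallenes with axial-to-central chirality transfer, combined with ester-tethered intramolecular Diels–Alder reactions. The carbocycle closes by suprafacial [4+2] addition (new bonds C1–C2 and C3–C4 of the later cyclohexane), and the temporary δ-lactone closes in the same event as the six-membered tether ring, fused at C1–C2, with the tether carbonyl necessarily exo because the CH2O arm on the allene terminus can reach the dienophile only from that side. C2 and the quaternary C3 follow from the E geometry of the dienophile (CH3 cis to the carbonyl), and C4 from the E-propenyl terminus together with the enforced exo topology, which places the homofarnesyl chain endo and therefore cis to the C4 methyl. The absolute sense is set by the allene axis, whose CH2O arm lies on one diene face only, and the ring fusion fixes the ylidene bond with the CH2O carbon cis to C2. The step needs a regiochemistry opposite to the weak electronic bias of the propenyl terminus and reaction at a β,β-disubstituted enoate; the short tether makes the bridged regioisomer inaccessible and the sp-hybridised diene terminus has low steric demand. High dilution and BHT should suppress allene oligomerisation.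

**Step 8**
Reactants: 11 bicyclic lactone
Product: 12 (7R,8R,8aS)-4,7,8-trimethyl-8-[(3E,7E)-4,8,12-trimethyltrideca-3,7,11-trien-1-yl]-3,7,8,8a-tetrahydro-1H-isochromen-1-ol (lactol, anomer mixture)
Conditions: DIBAL-H (1.1 equiv), CH2Cl2, −78 °C; Rochelle salt work-up
Reagents that add atoms: none
Why: Partial lactone reduction; the aluminium hemiacetal is stable at −78 °C, so reduction should stop at the lactol and no alkene is reduced.

**Step 9**
Reactants: 12 lactol
Product: 14 (2Z)-2-{(2S,3R,4R)-2-[(1E)-3-hydroxyprop-1-en-1-yl]-3,4-dimethyl-3-[(3E,7E)-4,8,12-trimethyltrideca-3,7,11-trien-1-yl]cyclohex-5-en-1-ylidene}propan-1-ol, via hydroxy aldehyde 13 (not isolated)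
Conditions: (2-hydroxyethyl)triphenylphosphonium bromide, n-BuLi (2 equiv per P), THF, −20 to 0 °C; then 12, 0 °C to rt
Reagents that add atoms: (2-hydroxyethyl)triphenylphosphonium bromide, OCC[P+](c1ccccc1)(c1ccccc1)c1ccccc1.[Br-]
Why: Wittig olefination of the ring-opened lactol with a β-oxido ylide adds the two missing carbons with their oxygen in one step; the fast reaction of the non-stabilised ylide is expected to outrun enolisation at ring C2, and the new alkene geometry (E expected) is immaterial.

**Step 10**
Reactants: 14 dienyl diol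
Product: 15 (2Z)-2-{(2S,3R,4R)-2-(3-hydroxypropyl)-3,4-dimethyl-3-[(3E,7E)-4,8,12-trimethyltrideca-3,7,11-trien-1-yl]cyclohexylidene}propan-1-ol
Conditions: 2-nitrobenzenesulfonohydrazide (excess), Et3N, CH2Cl2, rt
Reagents that add atoms: none
Why: Diimide reduction (concerted syn transfer of H2) is much faster for 1,2-disubstituted than for tri- and tetrasubstituted alkenes, so the ring C5=C6 and propenyl double bonds should be saturated while the polyene chain and the ylidene bond remain; no stereocentre is created.

**Step 11**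
Reactants: 15 saturated diol
Product: 16 (2Z)-2-{(2S,3R,4R)-2-(3-hydroxypropyl)-3,4-dimethyl-3-[(3E,7E)-4,8,12-trimethyltrideca-3,7,11-trien-1-yl]cyclohexylidene}propanal (target)
Conditions: activated MnO2, CH2Cl2, rt
Reagents that add atoms: none
Why: MnO2 should oxidise the allylic primary alcohol selectively over the saturated one (allylic oxidation), with retention of the Z geometry, which is also the less strained arrangement.

**Compound list**

1 | (2E,6E,10E)-geranylgeraniol | CC(C)=CCC/C(C)=C/CC/C(C)=C/CC/C(C)=C/CO | starting material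
2 | (2E,6E,10E)-geranylgeranial | CC(C)=CCC/C(C)=C/CC/C(C)=C/CC/C(C)=C/C=O | intermediate
3 | (2E,6E,10E)-geranylgeranic acid | CC(C)=CCC/C(C)=C/CC/C(C)=C/CC/C(C)=C/C(=O)O | intermediate
4 | (E)-crotonaldehyde | C/C=C/C=O | starting material
5 | tert-butyldimethyl(prop-2-yn-1-yloxy)silane | C#CCO[Si](C)(C)C(C)(C)C | starting material
6 | (4S,5E)-1-[(tert-butyldimethylsilyl)oxy]hept-5-en-2-yn-4-ol | C/C=C/[C@H](O)C#CCO[Si](C)(C)C(C)(C)C | intermediate
7 | (4S,5E)-1-[(tert-butyldimethylsilyl)oxy]hept-5-en-2-yn-4-yl methanesulfonate (not isolated) | C/C=C/[C@H](OS(C)(=O)=O)C#CCO[Si](C)(C)C(C)(C)C | intermediate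
8 | tert-butyldimethyl{[(aS,5E)-2-methylhepta-2,3,5-trien-1-yl]oxy}silane | CC(C)(C)[Si](C)(C)OCC(C)=[C@@]=C([H])/C=C/C | intermediate
9 | (aS,5E)-2-methylhepta-2,3,5-trien-1-ol | OCC(C)=[C@@]=C([H])/C=C/C | intermediate
10 | (aS,5E)-2-methylhepta-2,3,5-trien-1-yl (2E,6E,10E)-3,7,11,15-tetramethylhexadeca-2,6,10,14-tetraenoate | CC(C)=CCC/C(C)=C/CC/C(C)=C/CC/C(C)=C/C(=O)OCC(C)=[C@@]=C([H])/C=C/C | intermediate
11 | (7R,8R,8aS)-4,7,8-trimethyl-8-[(3E,7E)-4,8,12-trimethyltrideca-3,7,11-trien-1-yl]-3,7,8,8a-tetrahydro-1H-isochromen-1-one | CC(C)=CCC/C(C)=C/CC/C(C)=C/CC[C@]1(C)[C@H](C)C=CC2=C(C)COC(=O)[C@@H]12 | intermediate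
12 | corresponding lactol, (7R,8R,8aS)-…-3,7,8,8a-tetrahydro-1H-isochromen-1-ol (anomer mixture) | CC(C)=CCC/C(C)=C/CC/C(C)=C/CC[C@]1(C)[C@H](C)C=CC2=C(C)COC(O)[C@@H]12 | intermediate
13 | ring-opened hydroxy aldehyde of 12: cyclohex-5-ene carrying CHO at C2 and the (Z)-1-hydroxyprop-2-ylidene group at C1 (not isolated) | CC(C)=CCC/C(C)=C/CC/C(C)=C/CC[C@]1(C)[C@H](C)C=C/C(=C(\C)CO)[C@H]1C=O | intermediate
14 | (2Z)-2-{(2S,3R,4R)-2-[(1E)-3-hydroxyprop-1-en-1-yl]-3,4-dimethyl-3-[(3E,7E)-4,8,12-trimethyltrideca-3,7,11-trien-1-yl]cyclohex-5-en-1-ylidene}propan-1-ol | CC(C)=CCC/C(C)=C/CC/C(C)=C/CC[C@]1(C)[C@H](C)C=C/C(=C(\C)CO)[C@H]1/C=C/CO | intermediate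
15 | (2Z)-2-{(2S,3R,4R)-2-(3-hydroxypropyl)-3,4-dimethyl-3-[(3E,7E)-4,8,12-trimethyltrideca-3,7,11-trien-1-yl]cyclohexylidene}propan-1-ol | CC(C)=CCC/C(C)=C/CC/C(C)=C/CC[C@]1(C)[C@H](C)CC/C(=C(\C)CO)[C@H]1CCCO | intermediate
16 | (2Z)-2-{(2S,3R,4R)-2-(3-hydroxypropyl)-3,4-dimethyl-3-[(3E,7E)-4,8,12-trimethyltrideca-3,7,11-trien-1-yl]cyclohexylidene}propanal | CC(C)=CCC/C(C)=C/CC/C(C)=C/CC[C@]1(C)[C@H](C)CC/C(=C(\C)C=O)[C@H]1CCCO | target

**Totals.** 11 steps in all; longest linear sequence 9 steps (steps 3–11, from crotonaldehyde).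

**Steps most likely to fail**

1. Step 7. The cycloaddition may be too slow at the hindered β,β-disubstituted enoate, so that allene oligomerisation or a [3,3] acyloxy shift of the allenylmethyl ester takes over. The fallback changes the dienophile to a cationic one at the aldehyde oxidation level (ionic Diels–Alder reaction). It sets out from 2 and 9 and comes back at 12. Aldehyde 2 is condensed with two equivalents of 9 (PPTS, MgSO4, benzene) to the bis[(aS,5E)-2-methylhepta-2,3,5-trien-1-yl] acetal of geranylgeranial F1. Catalytic TMSOTf in CH2Cl2 at −78 °C should ionise F1 to an alkenyl oxocarbenium ion that cyclises with the tethered vinylallene in the same topology, giving the cyclic mixed acetal (O-allenylmethyl ether of lactol 12) F2. Mild aqueous acid (PPTS, acetone/H2O) hydrolyses F2 to lactol 12 and returns one equivalent of 9.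

2. Step 4. The cuprate may lose regiocontrol (allylic SN2′ at the propenyl group or direct SN2 on the doubly activated mesylate), and chirality transfer may erode. The fallback places the leaving group at the far end of a conjugated enyne and uses an anti 1,5-(SN2″) substitution. It sets out from 5 and comes back at 8. Commercial (S)-but-3-yn-2-ol F3 is converted with Cp2Zr(H)Cl then I2 into (2S,3E)-4-iodobut-3-en-2-ol F4. Sonogashira coupling of F4 with 5 (Pd(PPh3)2Cl2, CuI, Et3N) gives (2S,3E)-7-[(tert-butyldimethylsilyl)oxy]hept-3-en-5-yn-2-ol F5, which is acetylated (Ac2O, pyridine) to the acetate F6. Treatment of F6 with Me2CuLi in Et2O at −78 °C should deliver methyl to the alkyne terminus anti to the acetate, forming the E-propenyl allene 8 with the aS axis.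

3. Step 9. The strongly basic ylide may enolise the ring-opened β,γ-unsaturated aldehyde, epimerising ring C2 or moving the ylidene double bond into the ring. The fallback uses a neutral stabilised ylide and a separate reduction. It sets out from 12 and comes back at 14. Lactol 12 and methyl (triphenylphosphoranylidene)acetate in PhMe at 60 °C should give methyl (2E)-3-{(1S,5R,6R)-2-[(2Z)-1-hydroxypropan-2-ylidene]-5,6-dimethyl-6-[(3E,7E)-4,8,12-trimethyltrideca-3,7,11-trien-1-yl]cyclohex-3-en-1-yl}prop-2-enoate F7 under base-free conditions (which also disfavour oxa-Michael closure). DIBAL-H at −78 °C then reduces the ester of F7 to the allylic alcohol 14.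

**Further compounds**

F1 | step 7 | bis[(aS,5E)-2-methylhepta-2,3,5-trien-1-yl] acetal of (2E,6E,10E)-geranylgeranial | CC(C)=CCC/C(C)=C/CC/C(C)=C/CC/C(C)=C/C(OCC(C)=[C@@]=C([H])/C=C/C)OCC(C)=[C@@]=C([H])/C=C/C
F2 | step 7 | O-[(aS,5E)-2-methylhepta-2,3,5-trien-1-yl] ether of lactol 12 (cyclic mixed acetal, anomer mixture) | CC(C)=CCC/C(C)=C/CC/C(C)=C/CC[C@]1(C)[C@H](C)C=CC2=C(C)COC(OCC(C)=[C@@]=C([H])/C=C/C)[C@@H]12
F3 | step 4 | (S)-but-3-yn-2-ol | C[C@H](O)C#C
F4 | step 4 | (2S,3E)-4-iodobut-3-en-2-ol | C[C@H](O)/C=C/I
F5 | step 4 | (2S,3E)-7-[(tert-butyldimethylsilyl)oxy]hept-3-en-5-yn-2-ol | C[C@H](O)/C=C/C#CCO[Si](C)(C)C(C)(C)C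
F6 | step 4 | (2S,3E)-7-[(tert-butyldimethylsilyl)oxy]hept-3-en-5-yn-2-yl acetate | C[C@H](OC(C)=O)/C=C/C#CCO[Si](C)(C)C(C)(C)C
F7 | step 9 | methyl (2E)-3-{(1S,5R,6R)-2-[(2Z)-1-hydroxypropan-2-ylidene]-5,6-dimethyl-6-[(3E,7E)-4,8,12-trimethyltrideca-3,7,11-trien-1-yl]cyclohex-3-en-1-yl}prop-2-enoate | CC(C)=CCC/C(C)=C/CC/C(C)=C/CC[C@]1(C)[C@H](C)C=C/C(=C(\C)CO)[C@H]1/C=C/C(=O)OC
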